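Readings and results are simulated with made-up constants, and the scatter is random.

In a one-step world of first order, product in percent of the charge follows one time constant at any concentration, so Monday's and Tuesday's curves would lie on each other. That is the zero of our scale, and the two runs depart from it.

common to all: free catalyst 0.52 mol%; second catalyst 5.9 mol%
- Monday's: starting material 0.95 M; solid reagent 2 equiv; run made earlier
- Tuesday's: starting material 1.5 M; solid reagent 2 equiv; run made earlier
- flask: starting material 0.68 M; solid reagent 2.00 equiv; time 6.0 h

| run | time / h | product / % | starting material / % |
|---|---|---|---|
| Monday's | 0.667 | 0 | 65.8 |
| Monday's | 2.00 | 2.4 | 64.2 |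
| Monday's | 3.00 | 3.1 | 63.1 |
| Monday's | 5.00 | 6.2 | 61.9 |
| Monday's | 8.00 | 8.7 | 58.8 |
| Tuesday's | 0.500 | 0 | 65.2 |
| Tuesday's | 1.00 | 1.6 | 64.1 |
| Tuesday's | 2.00 | 2.6 | 63.0 |
| Tuesday's | 4.00 | 7.3 | 61.1 |
| Tuesday's | 8.00 | 13.3 | 56.4 |

(each reading ± 0.5 percentage points)

- given per volume of solution although it is solid: solid reagent
- steps that have been proposed: solid reagent <-> partner; partner + second catalyst + intermediate -> second catalyst + product; starting material + free catalyst <-> free catalyst + intermediate
- at the start none of the solid reagent is in solution

- west: doubling the amount of free catalyst, all else as stated
- south-west: doubling the dissolution coefficient of the solid reagent, all else as stated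
- south-east: doubling the solubility of the solid reagent, all else as stated

- amount of product at 6.0 h, in percent of the starting material charged
- concentration of partner in solution at 1.5 h, in percent of saturation
- the change that raises the amount of product at 6.0 h, in percent of the starting material charged most ("none" if none brings more than 2 percentage points) (west / south-west / south-east / none)
- amount of product at 6.0 h, in percent of the starting material charged, after south-west

Three steps are proposed. Solid reagent dissolves to partner, starting material goes reversibly to intermediate on free catalyst, and partner and intermediate meet on second catalyst to give product.

Take concentration first. By hand, second catalyst and intermediate scale with the charge, while dissolved partner stays at a level set by solubility, so percent per hour should grow in proportion to concentration. At 8.00 h, Tuesday's product over Monday's reads 1.53, against a concentration ratio of 1.58. We therefore carry the specific slope, the fraction of the charge turned into product per hour per molar of starting material, read from both runs as 0.0112 M⁻¹ h⁻¹.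

Next, free catalyst. Starting material reads 65.8 % at 0.667 h on Monday and 65.2 % at 0.500 h on Tuesday, with product at 0 %. The missing third we book as intermediate in a pre-equilibrium reached by then, so we expect no gain near the margin of 2 percentage points from west.

Then dissolving. Tuesday's product at 1.00 h reads 1.6 %, and the slope gives 1.68 %, so within the scatter of 0.5 points we read a lag shorter than that hour. In the new flask, an hour of slope is worth 0.76 points, less than the margin of 2 points, and south-west recovers a part of that lag.

Last, solubility. Partner enters the product step once, so by the proposed step south-east should double the slope, though no run has tested this.

For the new flask, our reckoning gives 4.58 %, and 9.16 % after south-east. We put partner close to its ceiling by 1.5 h, without a figure of our own. The forecast says 4.7 %, a little above ours, with partner at 97 % of saturation, south-east as the best change and 4.8 % after south-west: “Percent rate is therefore proportional to concentration”.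

The new flask gives 4.83 %, partner at 96.4 % of saturation at 1.5 h, and 5.00 % after south-west. The best change is south-east, which adds 4.6 points, against 0.044 points for west and 0.17 points for south-west.

    solid reagent ⇌ partner, rate k1*(cs1 - [partner]) while solid is left; crystals form when [partner] > cs1 (solubility = 0.250 M, k = 0.0400 min⁻¹)
    partner + second catalyst + intermediate → second catalyst + product (k = 0.0430 M⁻² min⁻¹)
    starting material + free catalyst ⇌ free catalyst + intermediate (K = 0.540, k = 8.50 M⁻¹ min⁻¹)

Over 6.0 h the new flask averaged 0.0118 M⁻¹ h⁻¹, against our 0.0112 M⁻¹ h⁻¹. For the same flask left until 15 h, our 0.0112 M⁻¹ h⁻¹ gives 11.4 %, and that flask holds 12.2 %.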